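Weigh the reagent with care when you repeat these two runs: they are a race for the starting material, and what you should follow is how much of it escapes the reagent.

in all of them: starting material 0.050 M; reagent 0.0475 M; time 2.5 d

| charge | temperature |
|---|---|
| Friday's | 110 °C |
| Monday's | 125 °C |

    starting material → side product (k1 = 0.013 h⁻¹, Ea1 = 117 kJ mol⁻¹)
    intermediate A → target (k2 = 0.23 h⁻¹, Ea2 = 111 kJ mol⁻¹)
    target ⇌ isomer of the product (K3 = 0.20, k3 = 0.017 h⁻¹, Ea3 = 121 kJ mol⁻¹, ΔH3 = −24.0 kJ mol⁻¹)
    intermediate B ⇌ intermediate D (K4 = 4.7, k4 = 1.3 h⁻¹, Ea4 = 121 kJ mol⁻¹, ΔH4 = −42.0 kJ mol⁻¹)
    starting material ⇌ intermediate A (K5 = 0.32, k5 = 1.9 h⁻¹, Ea5 = 104 kJ mol⁻¹, ΔH5 = −71.0 kJ mol⁻¹)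
    starting material + reagent → intermediate B (k6 = 15 M⁻¹ h⁻¹, Ea6 = 80.0 kJ mol⁻¹)
    reagent + intermediate B ⇌ intermediate C (K7 = 14 M⁻¹, k7 = 1.2 M⁻¹ h⁻¹, Ea7 = 97.0 kJ mol⁻¹, ΔH7 = −16.0 kJ mol⁻¹)
    (constants at 110 °C)

- the list of constants is for 110 °C, to be carried to other temperatures by the activation energies and enthalpies

1. which of the two there is more of at the end, Friday's (target / side product)
2. which of the two there is more of at the end, Monday's (target / side product)
3. how much target is there at the end, in percent of the starting material charged: Friday's
4. how much target is there at the end, in percent of the starting material charged: Monday's

Count everything in fractions of the starting material charged. The reagent charge is then 0.950. In Friday's flask starting material and intermediate A swap much faster than the reagent bites, and intermediate A falls back faster than it goes on to target. So intermediate A stands at 0.32 of the starting material, and the starting material leaks away at 0.0866 h⁻¹, against 0.713 h⁻¹ by the reagent at the start. Call the ratio of the leak to the reagent's rate at a reagent level of one charge the leak number, a selectivity factor, 0.115. Of what leaks, a share 0.850 goes towards target and the rest to side product. Target and isomer of the product then have time to level out, so divide the target side by one plus 0.20. I leave intermediate C out of this reckoning.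

Two extreme versions of Friday's flask can be done in the head. If the reagent were instantly fast, it would take what its charge allows, and the leak would get the remainder, giving 3.54% target. With no reagent the whole charge leaks, giving 70.8% target. The real flask lies between them: the reagent wins while its level stands above the leak number, and the leak wins below that.

Written out, the leaked share f obeys f = w ln(e/r). Here w is the leak number, e the reagent charge, and r the reagent left, which is e minus one plus f. Start with r equal to w, which gives 0.243. Put that back in and you get 0.184. The answers swing about the true one, so take the mean, 0.214. On Friday's flask that gives 15.1% target, and target leads.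

Carried to Monday's temperature, the leak number becomes 0.0880, smaller than Friday's. The target share falls to 0.695. The same two rounds give a leaked share of 0.183, hence 11.1% target, and target leads.

The forecast names target for Friday's and target for Monday's. It gives 15.5% target on Friday's (range 13.5% to 18%) and 11.5% on Monday's (range 10% to 13.5%), reasoning that product comes from “only the last fifth or so, once the reagent runs low”. Its figures are not the ones I reckoned.

The simulation gives 14.7% target against 3.23% side product on Friday's, and 10.9% against 5.60% on Monday's, so target leads in both.

Friday's target stays low through two things acting together, the path from starting material and reagent to intermediate B and the falling back of intermediate A to starting material. Strike the first and target reaches 69.4%; strike the second and it reaches 62.7%. The first stands in the bottom of the leak number, the second in its top, through 0.32. A simulated run shows what would put the forecast wrong: with the other amounts and the time held, Friday's target has moved by 6 points at 0.0385 M or 0.0665 M of reagent.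

Now take Friday's flask with 0.12 M of reagent, so e is 2.40. The reagent left now stands far above the leak number, so start from no leak at all. The two rounds average 0.0597, which means 4.23% target. The simulation gives 3.99% target in that flask.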